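The runs are simulated for substances that don't exist; scatter was added.

- We read every flask at 30 h, so we hold two amounts side by side: the coupling partner charged, and the partner that one charge of catalyst can turn over before it dies; a slow flask may still be running at the reading, short of both.

| setting | winter | dawn | birch | cedar | alder | maple | oak |
|---|---|---|---|---|---|---|---|
| substrate | 0.25 M | 0.25 M | 0.25 M | 0.25 M | 0.25 M | 0.25 M | 0.25 M |
| coupling partner | 0.043 M | 0.59 M | 0.0300 M | 0.0600 M | 0.120 M | 0.250 M | 0.500 M |
| free catalyst | 0.50 mM | 0.50 mM | 0.50 mM | 0.50 mM | 0.50 mM | 0.50 mM | 0.50 mM |
| remark | run made earlier | run made earlier |  |  |  |  |  |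
| time |  |  | 30 h | 30 h | 30 h | 30 h | 30 h |

| run | time / h | product / % |
|---|---|---|
| winter | 4.00 | 3 |
| winter | 10.0 | 8 |
| winter | 20.0 | 9 |
| winter | 30.0 | 13 |
| dawn | 2.50 | 14 |
| dawn | 6.00 | 22 |
| dawn | 12.0 | 21 |
| dawn | 30.0 | 23 |

(scatter of a reading: 1.5 percentage points)

- amount of product at the end, in percent of the substrate charged for birch, cedar, alder, maple, oak, in this order
- how that number moves from the first to the last of them (rises all the way / falls all the way / falls, then rises / rises, then falls / hardly changes)

- "hardly changes" means that all values lie within two and a half points (for a concentration: within two and a half percent of the largest)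

- The dawn run has partner to spare, and from 6.00 h its readings stand still at a mean of 22.0 %, which we call the catalyst ceiling.
- Taking one partner per product, that ceiling gives the critical partner charge 0.0550 M, the partner turned over in one catalyst life, or about 110 turnovers per catalyst.
- Dawn's charge lies far above this critical charge, while winter's lies below it, which makes the partner the limiting reagent in winter.
- The ratio of charge to critical charge runs from 0.545 in birch to 9.09 in oak.
- Winter reached 75.6 % of its partner supply at the reading, so we reckon birch at 9.07 %.
- We expect cedar to stand below the ceiling at the reading, and alder, maple and oak to level at the ceiling, assuming that dawn's ceiling holds at lower charges too.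
- The forecast gives 8 %, 16 %, 30 %, 45 % and 28 %, so its shape is rises, then falls: “Low partner is limited by rate and supply, and high partner by catalyst death”. We part from it from alder on, where our line stays flat at the ceiling and the forecast stands above it.
- The flasks give 9.67 %, 16.4 %, 21.8 %, 22.9 % and 23.0 %, so the shape is rises all the way.

    substrate + free catalyst → catalyst intermediate A (k = 4.80 /M/s)
    coupling partner + catalyst intermediate A ⇌ catalyst intermediate B (K = 2.00 /M, k = 0.100 /M/s)
    catalyst intermediate B ⇌ free catalyst + product (K = 0.140 M, k = 0.0390 /s)
    coupling partner + catalyst intermediate A → spent catalyst (k = 3.80 × 10⁻⁴ /M/s)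

- Oak stops at 23.0 %, close to the ceiling of 22.0 %, with 88 % of its partner left and spent catalyst at >99.9 %. Without the turning of partner and catalyst intermediate A into spent catalyst, oak reaches 99.8 %. Cedar, charged at 1.09 times the critical charge, has 16.4 % at the reading with 31 % of its partner left, and at 300 h it holds 22.4 %.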